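The cyclopentane of this daucane is cut at the bond between the isopropyl carbinol carbon C4 and the ring-fusion carbon C5. With C6 as a ketone, C4–C5–C6 is an aldol unit and the quaternary C1 is the β-carbon of the C5 enolate. One operation sets C1, C5 and C4 and closes the five-membered ring: copper-catalysed asymmetric conjugate methylation of an achiral 3-(4-methyl-3-oxopentyl)cyclohepta-2,5-dienone, then aldol closure of the aluminium enolate onto the side-chain ketone. The dienone comes from Birch dearomatisation of a phenol and one-carbon ring expansion. Directed reduction, directed epoxidation and benzoylation finish the route.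

Key step: step 8

Remark: daucane numbering is used for the bicyclic compounds: C1 quaternary ring-fusion carbon (CH3), C2 and C3 CH2, C4 carbinol carbon (iPr), C5 ring-fusion CH, C6 oxygen-bearing carbon, C7 CH2, C8 (CH3)=C9, C10 CH2. Compounds 10 and 12 carry a C8=C9 double bond β,γ to the C6 ketone and are assumed to be handled without base or strong acid.

Step 1
Reactants: 1 2-hydroxy-4-methylbenzaldehyde; 2 3-methylbutan-2-one
Product: 3 (E)-1-(2-hydroxy-4-methylphenyl)-4-methylpent-1-en-3-one
Conditions: NaOH (aq), EtOH, 0 °C → rt
Reagents that add atoms: none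
Why: Claisen–Schmidt aldol condensation, in which only the methyl side of 2 can dehydrate to the conjugated (E)-enone, so the methine side does not compete.

Step 2
Reactants: 3 (E)-1-(2-hydroxy-4-methylphenyl)-4-methylpent-1-en-3-one
Product: 4 1-(2-hydroxy-4-methylphenyl)-4-methylpentan-3-one
Conditions: H2 (1 atm), 10% Pd/C, EtOAc, rt
Reagents that add atoms: none
Why: Catalytic hydrogenation should reduce the conjugated C=C bond selectively over the dialkyl ketone and the arene.

Step 3
Reactants: 4 1-(2-hydroxy-4-methylphenyl)-4-methylpentan-3-one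
Product: 5 1-[2-(tert-butyldimethylsilyloxy)-4-methylphenyl]-4-methylpentan-3-one
Conditions: TBSCl, imidazole, DMF, rt
Reagents that add atoms: tert-butyldimethylsilyl chloride, CC(C)(C)[Si](C)(C)Cl
Why: Standard phenol silylation, which traps the open hydroxy ketone out of its equilibrium with the cyclic hemiketal and provides the silyl group that step 4 turns into a silyl enol ether.

Step 4
Reactants: 5 1-[2-(tert-butyldimethylsilyloxy)-4-methylphenyl]-4-methylpentan-3-one
Product: 6 1-[2-(tert-butyldimethylsilyloxy)-4-methylcyclohexa-1,4-dien-1-yl]-4-methylpentan-3-ol (racemic)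
Conditions: Li, liq. NH3, THF, t-BuOH, −78 → −33 °C; solid NH4Cl quench
Reagents that add atoms: none
Why: Birch reduction (dearomatisation) leaves the oxygen and both alkyl substituents on sp2 carbons, so a single 1-silyloxy-1,4-diene regioisomer should form; the ketone is reduced to the carbinol in the same operation and its stereocentre is erased in step 7.

Step 5
Reactants: 6 1-[2-(tert-butyldimethylsilyloxy)-4-methylcyclohexa-1,4-dien-1-yl]-4-methylpentan-3-ol
Product: 7 1-[6-(tert-butyldimethylsilyloxy)-4-methylbicyclo[4.1.0]hept-3-en-1-yl]-4-methylpentan-3-ol (racemic, diastereomer mixture)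
Conditions: Et2Zn, CH2I2, CH2Cl2, 0 °C → rt
Reagents that add atoms: diiodomethane, ICI
Why: Furukawa–Simmons–Smith cyclopropanation, in which the electrophilic zinc carbenoid should choose the electron-rich tetrasubstituted silyl enol ether (also reached from the zinc alkoxide of the side chain) over the trisubstituted alkene.

Step 6
Reactants: 7 1-[6-(tert-butyldimethylsilyloxy)-4-methylbicyclo[4.1.0]hept-3-en-1-yl]-4-methylpentan-3-ol
Product: 9 3-(3-hydroxy-4-methylpentyl)-6-methylcyclohepta-2,5-dien-1-one (racemic), via β-chloro ketone 8 (not isolated)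
Conditions: FeCl3 (2.5 equiv), DMF, 0 °C → rt; then NaOAc, MeOH, 50 °C
Reagents that add atoms: none
Why: Saegusa–Ito ring expansion: Fe(III) takes the silyl group, the iron cyclopropoxide cleaves the internal bond to the tertiary β-keto radical, chlorine transfer gives 8, and loss of HCl through the enolate on the chlorine side gives the cycloheptenone while the remote trisubstituted alkene stays unconjugated.

Step 7
Reactants: 9 3-(3-hydroxy-4-methylpentyl)-6-methylcyclohepta-2,5-dien-1-one
Product: 10 6-methyl-3-(4-methyl-3-oxopentyl)cyclohepta-2,5-dien-1-one (achiral)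
Conditions: Dess–Martin periodinane, NaHCO3, CH2Cl2, 0 °C → rt
Reagents that add atoms: none
Why: Dess–Martin oxidation of the secondary alcohol under buffered, non-basic conditions should leave the skipped dienone unisomerised.

Step 8
Reactants: 10 6-methyl-3-(4-methyl-3-oxopentyl)cyclohepta-2,5-dien-1-one
Product: 12 (1R,4R,5R)-4-hydroxydauc-8-en-6-one, via aluminium enolate 11 (not isolated)
Conditions: Me3Al (2 equiv), CuTC (5 mol %), chiral phosphoramidite ligand (10 mol %), Et2O, −30 °C, then 0 °C; aq. Rochelle salt
Reagents that add atoms: trimethylaluminium, C[Al](C)C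
Why: The Cu(I)–phosphoramidite complex transfers a methyl group from Me3Al to the β-carbon C1 of the cycloheptenone (1,4-addition), which makes the quaternary centre and, without any deprotonation, the C5=C6 dimethylaluminium enolate 11; this enolate adds to the side-chain isopropyl ketone and forms the C4–C5 bond. The closest known reaction types are the copper-catalysed asymmetric conjugate addition of trialkylaluminium reagents to 3-substituted cyclohept-2-enones and the conjugate addition–aldol cyclisation cascades of keto-enones. The cyclopentane closes in a 5-(enolexo)-exo-trig aldol mode. C1 is controlled by the chiral ligand (enantiomer chosen to give 1R, sense to be confirmed); C4 by the aluminium-bridged six-membered transition state, which holds the C4 oxygen next to O6 and the isopropyl group away from C6; C5 by the ring fusion, which is expected to settle as trans because the aluminium aldolate can revert to the same enolate and re-close until the isopropyl group sits anti to the angular methyl. The step needs 1,4- over 1,2-addition, a side-chain ketone that survives Me3Al, and an enolate that stays at C5 and does not move to the doubly activated C7; low temperature in ether, the hindered isopropyl ketone and the base-free generation of the enolate should secure these.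

Step 9
Reactants: 12 (1R,4R,5R)-4-hydroxydauc-8-en-6-one
Product: 13 (1R,4R,5S,6S)-dauc-8-ene-4,6-diol (jaeschkeanadiol)
Conditions: Me4NBH(OAc)3, MeCN/AcOH, −30 → −20 °C
Reagents that add atoms: none
Why: Evans–Saksena directed reduction, in which the boron bound to the C4 hydroxyl should deliver hydride to the face of the C6 carbonyl flanked by C4 and so give the 6S alcohol with O6 cis to H5, under conditions too mild to move the C8=C9 bond.

Step 10
Reactants: 13 (1R,4R,5S,6S)-dauc-8-ene-4,6-diol
Product: 14 (1R,4R,5S,6S,8R,9S)-8,9-epoxydaucane-4,6-diol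
Conditions: VO(acac)2 (5 mol %), t-BuOOH, CH2Cl2, 0 °C
Reagents that add atoms: tert-butyl hydroperoxide, CC(C)(C)OO
Why: Vanadium-catalysed hydroxyl-directed epoxidation, in which the homoallylic C6 hydroxyl should deliver oxygen to the face of C8=C9 on its own side and so set C8 and C9.

Step 11
Reactants: 14 (1R,4R,5S,6S,8R,9S)-8,9-epoxydaucane-4,6-diol
Product: 15 (1R,4R,5S,6S,8R,9S)-8,9-epoxy-4-hydroxydaucan-6-yl benzoate (target)
Conditions: Bz2O, Et3N, DMAP (cat.), CH2Cl2, rt
Reagents that add atoms: benzoic anhydride, O=C(OC(=O)c1ccccc1)c1ccccc1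
Why: DMAP-catalysed acylation should esterify only the secondary C6 hydroxyl (the tertiary C4 hydroxyl is inert), and the chloride-free reagent spares the epoxide.

Compound list
1 | 2-hydroxy-4-methylbenzaldehyde | Cc1ccc(C=O)c(O)c1 | starting material
2 | 3-methylbutan-2-one | CC(=O)C(C)C | starting material
3 | (E)-1-(2-hydroxy-4-methylphenyl)-4-methylpent-1-en-3-one | Cc1ccc(/C=C/C(=O)C(C)C)c(O)c1 | intermediate
4 | 1-(2-hydroxy-4-methylphenyl)-4-methylpentan-3-one | Cc1ccc(CCC(=O)C(C)C)c(O)c1 | intermediate
5 | 1-[2-(tert-butyldimethylsilyloxy)-4-methylphenyl]-4-methylpentan-3-one | Cc1ccc(CCC(=O)C(C)C)c(O[Si](C)(C)C(C)(C)C)c1 | intermediate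
6 | 1-[2-(tert-butyldimethylsilyloxy)-4-methylcyclohexa-1,4-dien-1-yl]-4-methylpentan-3-ol (racemic) | CC(C)C(O)CCC1=C(O[Si](C)(C)C(C)(C)C)CC(C)=CC1 | intermediate
7 | 1-[6-(tert-butyldimethylsilyloxy)-4-methylbicyclo[4.1.0]hept-3-en-1-yl]-4-methylpentan-3-ol (racemic, diastereomer mixture) | CC(C)C(O)CCC12CC=C(C)CC1(O[Si](C)(C)C(C)(C)C)C2 | intermediate
8 | 3-chloro-3-(3-hydroxy-4-methylpentyl)-6-methylcyclohept-5-en-1-one (not isolated) | CC(C)C(O)CCC1(Cl)CC=C(C)CC(=O)C1 | intermediate
9 | 3-(3-hydroxy-4-methylpentyl)-6-methylcyclohepta-2,5-dien-1-one (racemic) | CC(C)C(O)CCC1=CC(=O)CC(C)=CC1 | intermediate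
10 | 6-methyl-3-(4-methyl-3-oxopentyl)cyclohepta-2,5-dien-1-one | CC(C)C(=O)CCC1=CC(=O)CC(C)=CC1 | intermediate
11 | dimethylaluminium (3R)-3,6-dimethyl-3-(4-methyl-3-oxopentyl)cyclohepta-1,5-dien-1-olate (not isolated) | CC(C)C(=O)CC[C@]1(C)CC=C(C)CC(O[Al](C)C)=C1 | intermediate
12 | (1R,4R,5R)-4-hydroxydauc-8-en-6-one | CC(C)[C@]1(O)CC[C@]2(C)CC=C(C)CC(=O)[C@H]21 | intermediate
13 | (1R,4R,5S,6S)-dauc-8-ene-4,6-diol | CC(C)[C@]1(O)CC[C@]2(C)CC=C(C)C[C@H](O)[C@H]21 | intermediate
14 | (1R,4R,5S,6S,8R,9S)-8,9-epoxydaucane-4,6-diol | CC(C)[C@]1(O)CC[C@]2(C)C[C@@H]3O[C@]3(C)C[C@H](O)[C@H]21 | intermediate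
15 | (1R,4R,5S,6S,8R,9S)-8,9-epoxy-4-hydroxydaucan-6-yl benzoate | CC(C)[C@]1(O)CC[C@]2(C)C[C@@H]3O[C@]3(C)C[C@H](OC(=O)c3ccccc3)[C@H]21 | target

Total step count: 11
Longest linear sequence: 11 steps (1 → 15)

Steps most likely to fail

1. Step 8 (key step). The aldol may close under kinetic control on the face that carries the side chain and give the cis ring fusion with the wrong C4/C5 pair; five-ring closures onto a ring enolate normally favour cis, so this is the main stereochemical risk of the route. The aluminium enolate may also fail to add to the hindered ketone, or Me3Al may attack that ketone.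

2. Step 6. The silyl ether may resist Fe(III), the tertiary chloride may lose HCl towards the diene side, or the skipped double bond may migrate into conjugation during the acetate treatment. The fallback sets out from 6 and replaces the radical ring expansion by a cationic one. Dibromocarbene (CHBr3, KOt-Bu, pentane, −20 °C) adds to the silyl enol ether to give the 7,7-dibromocyclopropane F1. Warming in toluene with pyridine opens the cyclopropane with loss of the silyl bromide to the 2-bromo-3-(3-hydroxy-4-methylpentyl)-6-methylcyclohepta-2,5-dien-1-one F2. Pd(PPh3)4/Bu3SnH removes the vinylic bromine under neutral conditions. This returns to the route at 9.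

3. Step 10. The vanadium Lewis acid may open the new epoxide through transannular attack of the C4 hydroxyl, or the two hydroxyls may compete in directing the oxidant. The fallback sets out from 13 and reverses the order. The C6 hydroxyl is benzoylated first (Bz2O, Et3N, DMAP) to the 6-benzoate F3. F3 is then epoxidised with buffered mCPBA (NaHCO3, CH2Cl2, 0 °C). The face is then chosen by the substrate alone, so an epimeric epoxide may have to be separated. This arrives directly at 15.

Further compounds
F1 | step 6 | 1-[7,7-dibromo-6-(tert-butyldimethylsilyloxy)-4-methylbicyclo[4.1.0]hept-3-en-1-yl]-4-methylpentan-3-ol | CC(C)C(O)CCC12CC=C(C)CC1(O[Si](C)(C)C(C)(C)C)C2(Br)Br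
F2 | step 6 | 2-bromo-3-(3-hydroxy-4-methylpentyl)-6-methylcyclohepta-2,5-dien-1-one | CC(C)C(O)CCC1=C(Br)C(=O)CC(C)=CC1
F3 | step 10 | (1R,4R,5S,6S)-4-hydroxydauc-8-en-6-yl benzoate | CC(C)[C@]1(O)CC[C@]2(C)CC=C(C)C[C@H](OC(=O)c3ccccc3)[C@H]21
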